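Ring C is disconnected at C3–C4 and O1–C8a. In one pot the lithium enolate of a ring B methyl ketone, already carrying the threo (7''R,8''R) arylglycerol ether, is C-aroylated by 2,4,6-trifluorobenzoyl chloride, and the diketonate oxygen then displaces an ortho fluoride, closing the pyranone as a 5,7-difluoroflavone. The step exploits the C4 carbonyl on C4a of ring A, which is ortho to C8a and C5 and para to C7 and so activates all three C–F bonds: one closes ring C, the other two are later exchanged for benzyloxy groups. C2 is then set by asymmetric hydrogenation; the side chain comes from an Evans syn-glycolate aldol.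

Key step: step 6

Remark: flavonoid numbering is used (O1, C2, C3, C4, C4a, C5–C8, C8a; side chain C7'' carbinol, C8'' aryloxy carbon, C9'' CH2OH); Ar* stands for the 4-{[(4R,5R)-4-[4-(benzyloxy)phenyl]-2,2-dimethyl-1,3-dioxan-5-yl]oxy}-3,5-dimethoxyphenyl group; compound 2 is assumed to be a catalogue compound.

Step 1
Reactants: 1 4-bromo-2,6-dimethoxyphenol; 2 (4S)-4-benzyl-3-(2-chloroacetyl)-1,3-oxazolidin-2-one
Product: 3 (4S)-4-benzyl-3-[2-(4-bromo-2,6-dimethoxyphenoxy)acetyl]-1,3-oxazolidin-2-one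
Conditions: K2CO3, NaI (cat.), acetone, 50 °C
Reagents that add atoms: none
Why: Williamson ether synthesis with Finkelstein catalysis: the hindered phenoxide should displace halide at the SN2-activated α-carbon much faster than it attacks the imide carbonyl, and the auxiliary stereocenter is not touched.

Step 2
Reactants: 3 (4S)-4-benzyl-3-[2-(4-bromo-2,6-dimethoxyphenoxy)acetyl]-1,3-oxazolidin-2-one; 4 4-(benzyloxy)benzaldehyde
Product: 6 (4S)-4-benzyl-3-[(2S,3R)-3-[4-(benzyloxy)phenyl]-2-(4-bromo-2,6-dimethoxyphenoxy)-3-hydroxypropanoyl]-1,3-oxazolidin-2-one, via Z-boron enolate 5 (not isolated)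
Conditions: Bu2BOTf, i-Pr2NEt, CH2Cl2, 0 °C; then 4, −78 → 0 °C; pH 7 buffer, MeOH, 30% H2O2, 0 °C
Reagents that add atoms: none
Why: Evans syn-aldol reaction: the Z-boron enolate 5 reacts through a Zimmerman–Traxler chair in which the benzyl group of the (S)-auxiliary blocks one enolate face, which should set C2 (S) and C3 (R) of the acyl chain together as the syn pair that becomes the threo (7''R,8''R) unit.

Step 3
Reactants: 6 syn-aldol adduct
Product: 7 (1R,2R)-1-[4-(benzyloxy)phenyl]-2-(4-bromo-2,6-dimethoxyphenoxy)propane-1,3-diol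
Conditions: LiBH4, H2O (1 equiv), THF, 0 °C → rt
Reagents that add atoms: none
Why: Reductive cleavage of the N-acyloxazolidinone by LiBH4 occurs at the exocyclic carbonyl and leaves both stereocenters untouched (the descriptor at the aryloxy carbon changes from S to R only because the CIP priorities change).

Step 4
Reactants: 7 (1R,2R)-diol
Product: 8 (4R,5R)-4-[4-(benzyloxy)phenyl]-5-(4-bromo-2,6-dimethoxyphenoxy)-2,2-dimethyl-1,3-dioxane (Ar*–Br)
Conditions: Me2C(OMe)2, PPTS (cat.), CH2Cl2, rt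
Reagents that add atoms: 2,2-dimethoxypropane, COC(C)(C)OC
Why: Acid-catalysed transketalisation ties the 1,3-diol into a 1,3-dioxane with the aryl and aryloxy groups cis; no epimerisation is expected under PPTS.

Step 5
Reactants: 8 aryl bromide Ar*–Br
Product: 10 1-Ar*-ethan-1-one (Ar*–COCH3), via aryllithium 9 (not isolated)
Conditions: n-BuLi, THF, −78 °C; then MeC(O)N(OMe)Me, −78 → 0 °C; aq. NH4Cl
Reagents that add atoms: N-methoxy-N-methylacetamide, CC(=O)N(C)OC
Why: Bromine–lithium exchange followed by Weinreb ketone synthesis: the aryllithium 9 should add only once because the chelated tetrahedral adduct survives until work-up.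

Step 6
Reactants: 10 methyl ketone Ar*–COCH3; 11 2,4,6-trifluorobenzoyl chloride
Product: 14 2-Ar*-5,7-difluoro-4H-chromen-4-one, via lithium enolate 12 (not isolated), via 1,3-diketone 13 (not isolated)
Conditions: LiN(SiMe3)2 (2.1 equiv), THF, −78 °C; then 11, −78 → 0 °C; then DMF, 70 °C
Reagents that add atoms: none
Why: The lithium enolate 12 is C-aroylated by 11 (Claisen-type acylation, forming C3–C4) to give diketone 13, which the second equivalent of base deprotonates at once; on warming in DMF the enolate oxygen on the ring B side attacks C8a, ortho to the aroyl carbonyl, and fluoride leaves from the Meisenheimer intermediate (intramolecular SNAr, forming O1–C8a). The closest known reaction type is the one-pot chromone synthesis from ketone enolates and 2-fluorobenzoyl chlorides, the oxygen counterpart of the Grohe–Heitzer quinolone cycloaroylation. Ring C closes in a six-membered mode that is formally a 6-endo-trig conjugate addition to the C4=O/C4a=C8a vinylogous acyl fluoride followed by elimination, whereas closure through C3 or through the C4 oxygen would need a four-membered ring. No stereocenter is formed (C2 is trigonal here and is set in step 8) and the two side-chain centers carry no acidic hydrogen. The step needs C- over O-acylation, which the lithium counterion in THF at low temperature favours, and mono-acylation, which the deprotonated diketone secures. Regiochemistry of closure is not an issue because both ortho positions of the symmetric 2,4,6-trifluorophenyl group carry fluorine and the para fluorine cannot be reached.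

Step 7
Reactants: 14 2-Ar*-5,7-difluoro-4H-chromen-4-one
Product: 15 5,7-bis(benzyloxy)-2-Ar*-4H-chromen-4-one
Conditions: BnOH, NaH, DMF, 0 → 60 °C
Reagents that add atoms: benzyl alcohol, OCc1ccccc1
Why: Twofold SNAr: benzyl alkoxide should replace the fluorides at C7 (para) and C5 (ortho), both activated by the C4 carbonyl, as known for 5,7-difluorochromones and fluoroquinolones.

Step 8
Reactants: 15 5,7-bis(benzyloxy)-2-Ar*-4H-chromen-4-one
Product: 16 (2S,4S)-5,7-bis(benzyloxy)-2-Ar*-chroman-4-ol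
Conditions: [Ru(cod)(2-methylallyl)2] (5 mol %), (R,R)-SINpEt·HBF4 (10 mol %), KOtBu (15 mol %), H2 (100 bar), toluene, 40 °C
Reagents that add atoms: none
Why: Ruthenium–NHC-catalysed asymmetric hydrogenation of flavones: H2 is delivered syn to C2=C3 from the face chosen by the chiral carbene ligand (Re face at C2 for 2S; the ligand antipode is to be confirmed on 5,7-bis(benzyloxy)flavone), and the ketone is then reduced to the expected cis alcohol, whose C4 center is removed in step 9.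

Step 9
Reactants: 16 (2S,4S)-flavan-4-ol
Product: 17 (2S)-5,7-bis(benzyloxy)-2-Ar*-chroman-4-one
Conditions: Dess–Martin periodinane, NaHCO3, CH2Cl2, 0 °C → rt
Reagents that add atoms: none
Why: Buffered Dess–Martin oxidation of the benzylic secondary alcohol avoids both acid (ionisation of the electron-rich flavan-4-ol) and base (ring opening to the chalcone), so the C2 stereocenter should be preserved.

Step 10
Reactants: 17 (2S)-flavanone acetonide
Product: 18 (2S)-5,7-bis(benzyloxy)-2-[4-[[(1R,2R)-1-[4-(benzyloxy)phenyl]-1,3-dihydroxypropan-2-yl]oxy]-3,5-dimethoxyphenyl]chroman-4-one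
Conditions: AcOH/H2O (4:1), 40 °C
Reagents that add atoms: none
Why: Mild acid-catalysed acetal hydrolysis frees the 1,3-diol without ionising the C7'' benzylic position (its aryl group is still an O-benzyl ether) and without enolising the flavanone.

Step 11
Reactants: 18 tri-O-benzyl diol
Product: 19 (2S)-5,7-dihydroxy-2-[4-[[(1R,2R)-1,3-dihydroxy-1-(4-hydroxyphenyl)propan-2-yl]oxy]-3,5-dimethoxyphenyl]chroman-4-one (target)
Conditions: H2 (1 atm), 10% Pd/C, EtOAc/MeOH, rt
Reagents that add atoms: none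
Why: Hydrogenolysis of the three aryl benzyl ethers under neutral conditions should be faster than cleavage of the secondary benzylic C7''–OH or C2–O1 bonds and does not touch C2 or the ketone.

Compound list
1 | 4-bromo-2,6-dimethoxyphenol | COc1cc(Br)cc(OC)c1O | starting material
2 | (4S)-4-benzyl-3-(2-chloroacetyl)-1,3-oxazolidin-2-one | O=C(CCl)N1[C@@H](Cc2ccccc2)COC1=O | starting material
3 | (4S)-4-benzyl-3-[2-(4-bromo-2,6-dimethoxyphenoxy)acetyl]-1,3-oxazolidin-2-one | COc1cc(Br)cc(OC)c1OCC(=O)N1[C@@H](Cc2ccccc2)COC1=O | intermediate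
4 | 4-(benzyloxy)benzaldehyde | O=Cc1ccc(OCc2ccccc2)cc1 | starting material
5 | (4S)-4-benzyl-3-[(Z)-2-(4-bromo-2,6-dimethoxyphenoxy)-1-(dibutylboranyloxy)ethenyl]-1,3-oxazolidin-2-one (Z-boron enolate of 3) | CCCCB(CCCC)O/C(=C\Oc1c(OC)cc(Br)cc1OC)N1[C@@H](Cc2ccccc2)COC1=O | intermediate
6 | (4S)-4-benzyl-3-[(2S,3R)-3-[4-(benzyloxy)phenyl]-2-(4-bromo-2,6-dimethoxyphenoxy)-3-hydroxypropanoyl]-1,3-oxazolidin-2-one | O=C([C@@H](Oc1c(OC)cc(Br)cc1OC)[C@H](O)c1ccc(OCc2ccccc2)cc1)N1[C@@H](Cc2ccccc2)COC1=O | intermediate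
7 | (1R,2R)-1-[4-(benzyloxy)phenyl]-2-(4-bromo-2,6-dimethoxyphenoxy)propane-1,3-diol | OC[C@@H](Oc1c(OC)cc(Br)cc1OC)[C@H](O)c1ccc(OCc2ccccc2)cc1 | intermediate
8 | (4R,5R)-4-[4-(benzyloxy)phenyl]-5-(4-bromo-2,6-dimethoxyphenoxy)-2,2-dimethyl-1,3-dioxane | CC1(C)OC[C@@H](Oc2c(OC)cc(Br)cc2OC)[C@H](O1)c1ccc(OCc2ccccc2)cc1 | intermediate
9 | [4-[[(4R,5R)-4-[4-(benzyloxy)phenyl]-2,2-dimethyl-1,3-dioxan-5-yl]oxy]-3,5-dimethoxyphenyl]lithium | CC1(C)OC[C@@H](Oc2c(OC)cc([Li])cc2OC)[C@H](O1)c1ccc(OCc2ccccc2)cc1 | intermediate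
10 | 1-[4-[[(4R,5R)-4-[4-(benzyloxy)phenyl]-2,2-dimethyl-1,3-dioxan-5-yl]oxy]-3,5-dimethoxyphenyl]ethan-1-one | CC1(C)OC[C@@H](Oc2c(OC)cc(C(C)=O)cc2OC)[C@H](O1)c1ccc(OCc2ccccc2)cc1 | intermediate
11 | 2,4,6-trifluorobenzoyl chloride | O=C(Cl)c1c(F)cc(F)cc1F | starting material
12 | lithium 1-[4-[[(4R,5R)-4-[4-(benzyloxy)phenyl]-2,2-dimethyl-1,3-dioxan-5-yl]oxy]-3,5-dimethoxyphenyl]ethen-1-olate | CC1(C)OC[C@@H](Oc2c(OC)cc(C(=C)O[Li])cc2OC)[C@H](O1)c1ccc(OCc2ccccc2)cc1 | intermediate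
13 | 1-[4-[[(4R,5R)-4-[4-(benzyloxy)phenyl]-2,2-dimethyl-1,3-dioxan-5-yl]oxy]-3,5-dimethoxyphenyl]-3-(2,4,6-trifluorophenyl)propane-1,3-dione | CC1(C)OC[C@@H](Oc2c(OC)cc(C(=O)CC(=O)c3c(F)cc(F)cc3F)cc2OC)[C@H](O1)c1ccc(OCc2ccccc2)cc1 | intermediate
14 | 2-[4-[[(4R,5R)-4-[4-(benzyloxy)phenyl]-2,2-dimethyl-1,3-dioxan-5-yl]oxy]-3,5-dimethoxyphenyl]-5,7-difluoro-4H-chromen-4-one | CC1(C)OC[C@@H](Oc2c(OC)cc(-c3cc(=O)c4c(F)cc(F)cc4o3)cc2OC)[C@H](O1)c1ccc(OCc2ccccc2)cc1 | intermediate
15 | 5,7-bis(benzyloxy)-2-[4-[[(4R,5R)-4-[4-(benzyloxy)phenyl]-2,2-dimethyl-1,3-dioxan-5-yl]oxy]-3,5-dimethoxyphenyl]-4H-chromen-4-one | CC1(C)OC[C@@H](Oc2c(OC)cc(-c3cc(=O)c4c(OCc5ccccc5)cc(OCc5ccccc5)cc4o3)cc2OC)[C@H](O1)c1ccc(OCc2ccccc2)cc1 | intermediate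
16 | (2S,4S)-5,7-bis(benzyloxy)-2-[4-[[(4R,5R)-4-[4-(benzyloxy)phenyl]-2,2-dimethyl-1,3-dioxan-5-yl]oxy]-3,5-dimethoxyphenyl]-3,4-dihydro-2H-chromen-4-ol | CC1(C)OC[C@@H](Oc2c(OC)cc([C@@H]3C[C@H](O)c4c(OCc5ccccc5)cc(OCc5ccccc5)cc4O3)cc2OC)[C@H](O1)c1ccc(OCc2ccccc2)cc1 | intermediate
17 | (2S)-5,7-bis(benzyloxy)-2-[4-[[(4R,5R)-4-[4-(benzyloxy)phenyl]-2,2-dimethyl-1,3-dioxan-5-yl]oxy]-3,5-dimethoxyphenyl]-2,3-dihydro-4H-chromen-4-one | CC1(C)OC[C@@H](Oc2c(OC)cc([C@@H]3CC(=O)c4c(OCc5ccccc5)cc(OCc5ccccc5)cc4O3)cc2OC)[C@H](O1)c1ccc(OCc2ccccc2)cc1 | intermediate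
18 | (2S)-5,7-bis(benzyloxy)-2-[4-[[(1R,2R)-1-[4-(benzyloxy)phenyl]-1,3-dihydroxypropan-2-yl]oxy]-3,5-dimethoxyphenyl]-2,3-dihydro-4H-chromen-4-one | COc1cc([C@@H]2CC(=O)c3c(OCc4ccccc4)cc(OCc4ccccc4)cc3O2)cc(OC)c1O[C@H](CO)[C@H](O)c1ccc(OCc2ccccc2)cc1 | intermediate
19 | (2S)-5,7-dihydroxy-2-[4-[[(1R,2R)-1,3-dihydroxy-1-(4-hydroxyphenyl)propan-2-yl]oxy]-3,5-dimethoxyphenyl]-2,3-dihydro-4H-chromen-4-one | COc1cc([C@@H]2CC(=O)c3c(O)cc(O)cc3O2)cc(OC)c1O[C@H](CO)[C@H](O)c1ccc(O)cc1 | target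

Total step count: 11. Longest linear sequence: 11 steps (1 → 19); compounds 2, 4 and 11 enter as purchased materials.

Steps most likely to fail

1. Step 8. What may go wrong: weak facial discrimination at C2 by the catalyst on a large substrate with a bulky 5-benzyloxy group beside the carbonyl, stalled conversion, or partial saturation of electron-rich rings. The fallback sets out from 15 and comes back at 17. Flavone 15 is reduced at C2=C3 without stereocontrol by conjugate hydride delivery with LiBH(s-Bu)3 (THF, −78 °C) to the mixture of C2 epimers of the protected flavanone F1. This mixture is resolved kinetically by asymmetric transfer hydrogenation with RuCl(p-cymene)[(R,R)-TsDPEN] or its antipode (HCO2H/Et3N, EtOAc), chosen so that the 2R epimer is reduced to the cis-(2R,4R)-flavan-4-ol F2 while the 2S ketone 17 is left. Ketone and alcohol are separated by chromatography; the alcohol can be re-oxidised and re-equilibrated at C2 for recycling.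

2. Step 6. What may go wrong: O-acylation or double acylation of the enolate in place of clean C-acylation, and slow ring closure of the chelated lithium diketonate. The fallback sets out from 8 and comes back at 15, building ring C the classical way. Bromide 8 is lithiated (n-BuLi, THF, −78 °C) and carboxylated with CO2 to 4-{[(4R,5R)-4-[4-(benzyloxy)phenyl]-2,2-dimethyl-1,3-dioxan-5-yl]oxy}-3,5-dimethoxybenzoic acid F3. This acid is esterified (EDC·HCl, DMAP, CH2Cl2) with commercial 1-[2,4-bis(benzyloxy)-6-hydroxyphenyl]ethan-1-one to the 2-acetyl-3,5-bis(benzyloxy)phenyl ester F4. Baker–Venkataraman rearrangement (KOtBu, THF) should give the 1-[2,4-bis(benzyloxy)-6-hydroxyphenyl]-3-Ar*-propane-1,3-dione F5. Cyclodehydration (cat. TsOH, toluene, 80 °C, followed by 2,2-dimethoxypropane/PPTS if the acetonide has partly opened) gives 15 and makes step 7 unnecessary.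

3. Step 7. What may go wrong: stalling after the first substitution at C7, because the new alkoxy group deactivates ring A toward displacement at C5, and reversible alkoxide addition at C2 that opens the pyranone. The fallback sets out from 10 and comes back at 15, installing both benzyloxy groups before the annulation. Commercial methyl 2,4,6-trifluorobenzoate is treated with BnOH/NaH (2 equiv, THF) to give methyl 2,4-bis(benzyloxy)-6-fluorobenzoate F6, separated from any 2,6-isomer. It is saponified (LiOH, THF/H2O) to 2,4-bis(benzyloxy)-6-fluorobenzoic acid F7 and converted (oxalyl chloride, cat. DMF, CH2Cl2) into 2,4-bis(benzyloxy)-6-fluorobenzoyl chloride F8. The one-pot procedure of step 6 with 10 and this acid chloride then passes through the 1-Ar*-3-[2,4-bis(benzyloxy)-6-fluorophenyl]propane-1,3-dione F9, which closes at the only remaining C–F carbon to give 15.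

Further compounds
F1 | step 8 | (2RS)-5,7-bis(benzyloxy)-2-[4-[[(4R,5R)-4-[4-(benzyloxy)phenyl]-2,2-dimethyl-1,3-dioxan-5-yl]oxy]-3,5-dimethoxyphenyl]-2,3-dihydro-4H-chromen-4-one (mixture of C2 epimers) | CC1(C)OC[C@@H](Oc2c(OC)cc(C3CC(=O)c4c(OCc5ccccc5)cc(OCc5ccccc5)cc4O3)cc2OC)[C@H](O1)c1ccc(OCc2ccccc2)cc1
F2 | step 8 | (2R,4R)-5,7-bis(benzyloxy)-2-[4-[[(4R,5R)-4-[4-(benzyloxy)phenyl]-2,2-dimethyl-1,3-dioxan-5-yl]oxy]-3,5-dimethoxyphenyl]-3,4-dihydro-2H-chromen-4-ol | CC1(C)OC[C@@H](Oc2c(OC)cc([C@H]3C[C@@H](O)c4c(OCc5ccccc5)cc(OCc5ccccc5)cc4O3)cc2OC)[C@H](O1)c1ccc(OCc2ccccc2)cc1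
F3 | step 6 | 4-[[(4R,5R)-4-[4-(benzyloxy)phenyl]-2,2-dimethyl-1,3-dioxan-5-yl]oxy]-3,5-dimethoxybenzoic acid | CC1(C)OC[C@@H](Oc2c(OC)cc(C(=O)O)cc2OC)[C@H](O1)c1ccc(OCc2ccccc2)cc1
F4 | step 6 | 2-acetyl-3,5-bis(benzyloxy)phenyl 4-[[(4R,5R)-4-[4-(benzyloxy)phenyl]-2,2-dimethyl-1,3-dioxan-5-yl]oxy]-3,5-dimethoxybenzoate | CC1(C)OC[C@@H](Oc2c(OC)cc(C(=O)Oc3cc(OCc4ccccc4)cc(OCc4ccccc4)c3C(C)=O)cc2OC)[C@H](O1)c1ccc(OCc2ccccc2)cc1
F5 | step 6 | 1-[2,4-bis(benzyloxy)-6-hydroxyphenyl]-3-[4-[[(4R,5R)-4-[4-(benzyloxy)phenyl]-2,2-dimethyl-1,3-dioxan-5-yl]oxy]-3,5-dimethoxyphenyl]propane-1,3-dione | CC1(C)OC[C@@H](Oc2c(OC)cc(C(=O)CC(=O)c3c(O)cc(OCc4ccccc4)cc3OCc3ccccc3)cc2OC)[C@H](O1)c1ccc(OCc2ccccc2)cc1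
F6 | step 7 | methyl 2,4-bis(benzyloxy)-6-fluorobenzoate | COC(=O)c1c(F)cc(OCc2ccccc2)cc1OCc1ccccc1
F7 | step 7 | 2,4-bis(benzyloxy)-6-fluorobenzoic acid | OC(=O)c1c(F)cc(OCc2ccccc2)cc1OCc1ccccc1
F8 | step 7 | 2,4-bis(benzyloxy)-6-fluorobenzoyl chloride | O=C(Cl)c1c(F)cc(OCc2ccccc2)cc1OCc1ccccc1
F9 | step 7 | 1-[2,4-bis(benzyloxy)-6-fluorophenyl]-3-[4-[[(4R,5R)-4-[4-(benzyloxy)phenyl]-2,2-dimethyl-1,3-dioxan-5-yl]oxy]-3,5-dimethoxyphenyl]propane-1,3-dione | CC1(C)OC[C@@H](Oc2c(OC)cc(C(=O)CC(=O)c3c(F)cc(OCc4ccccc4)cc3OCc3ccccc3)cc2OC)[C@H](O1)c1ccc(OCc2ccccc2)cc1
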